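## Structural features

Labels used throughout: ring A is the resorcinol ring, ring B the catechol ring inside the polycycle, ring C the central mono-phenol ring and ring D the pendant catechol ring; C7 is the CH2 and C8 the CH of the bridge between rings A and C, C9 is the CH that carries ring D, and C10 is the CH2 between C9 and ring C. The target (C28H22O7) is a 9,10-dihydrophenanthrene (rings A and C joined by a biaryl bond and bridged by C7–C8) fused through the C8–ring C bond to a 10,11-dihydro-5H-dibenzo[a,d]cycloheptene (rings B and C bridged by C8 on one side and by C9–C10 on the other). Ring C is pentasubstituted with three contiguous carbon substituents (ring A, C8, C10), and the A–C biaryl bond carries three ortho substituents. The stereocenters C8 (S) and C9 (R) are both doubly benzylic methines on adjacent carbons of ring B, 1,4 to each other on the seven-membered ring, with H8 and H9 cis. Fragile features are the seven free phenols (two catechols, prone to air oxidation) and above all C8: a positive charge there, once C7 is attached inside the biaryl-bridged ring, would lose a C7 proton and give an aromatic 9-arylphenanthrene irreversibly. The real difficulty is therefore the C7–C8 bond and the configuration of C8 at the junction of the six- and seven-membered rings, which have to be made next to a crowded biaryl without cation chemistry at C8, together with the cis relation to C9. The key step exploits that C7 and C8 are both benzylic and face each other across the A–C biaryl: a nitrogen atom between them gives a 6,7-dihydro-5H-dibenzo[c,e]azepine, a ring type whose 1,1-diazene is known to lose N2 and close to 9,10-dihydrophenanthrene, and with nitrogen in place C8 is an imine carbon that can be reduced enantioselectively before C7 is joined to it. A second feature is used in the assembly: rings B and D are the same 3,4-dioxygenated aryl group on C9, so both come from one symmetric diaryl ketone and C9 becomes a stereocenter only when ring B is tied to C8.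

## Logic of the disconnections

20 to 19. The seven O–H bonds of 20 are traced back to O–CH3 bonds. Free catechols would not survive the bases, palladium steps and the amine chemistry of the route; as ethers every intermediate is neutral and easy to purify. The forward step must cleave seven methyl ethers without touching the two benzylic methines.

19 to 17 (key disconnection). The C7–C8 bond is cut and an NH is placed between the two carbons. The bond cannot be made by ionic chemistry at C8 because of the phenanthrene sink. The six-membered carbocycle becomes an azepine that forms by simple C=N condensation, and the C8 stereocenter becomes a C–N stereocenter that hydride addition can set. In one sentence: nitrogen is excised from 17 so that C7 and C8 join and the azepine contracts to the dihydrophenanthrene of 19. The forward step must extrude nitrogen with retention at C8 and leave C9 alone.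

17 to 16. The C9–H and C10–H bonds are cut to give the C9=C10 alkene. This removes the C9 stereocenter, which C8 can control through the shape of the seven-membered ring, and the alkene is what the ring-forming cascade delivers anyway. The forward step needs hydrogen delivery to the face that carries H8 and must spare the benzylic C–N bonds.

16 to 15. The C8–H bond is cut to give the C8=N bond. The last stereocenter disappears and the molecule becomes achiral. The forward step needs a catalyst that selects one face of a cyclic diaryl ketimine.

15 to 13. The C8=N bond is cut to a C8 ketone and a carbamate-protected C7 amine. The azepine ring opens to a biaryl whose two halves are independent. The forward step needs deprotection and an intramolecular condensation with a hindered diaryl ketone.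

13 to 8 and 12. The A–C biaryl bond is cut. This is the convergent point; both partners carry all their oxygen atoms. The forward step is a cross-coupling that forms a tri-ortho-substituted biaryl next to a ketone.

8 to 7 to 6. The O–S bond of 8 is cut, and the O–H of 7 is traced to an O–CH3 of 6. The one methoxy group that lies peri to the C8 carbonyl is singled out by chelation, so ring C needs no special protecting group. The forward steps need selectivity for one of six methoxy groups.

6 to 4. The C8–ring B bond is cut (acyl–aryl), and the C9=C10 alkene is traced back to a C9–O bond. An acylium at C8 is the one cation at that carbon that cannot eliminate, and a C9 with two identical aryl groups always has one of them cis to the acid. The tricyclic ketone becomes a bicyclic lactone. The forward step needs ring closure to a seven-membered ring at the aryl position para to a methoxy group.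

4 to 1 and 2. The C9–C10 bond and the lactone C–O bond are cut. Rings B and D arrive together in 2, ring C with C8 and C10 in 1. The forward step needs benzylic deprotonation of 1 next to its ester and addition to a diaryl ketone.

12 to 11 to 9 and 10. The C–B bond of 12 and the C7–N bond of 11 are cut. Ring A arrives with C7, the nitrogen and the halogen in place. The forward steps need a reductive N-alkylation and a borylation of a hindered bromide.

## Other disconnections considered

Alternative 1: the first route that comes to mind. Cut the C8–ring B bond as a Friedel–Crafts alkylation on a finished dihydrophenanthrene. The forward key step would ionise the benzylic alcohol A1 (C8–OH, A–C biaryl and six-membered ring already closed) and let one 3,4-dimethoxyphenyl ring capture the C8 cation. In A1 that cation sits next to the C7 hydrogens inside the biaryl-bridged ring, so E1 loss to an aromatic phenanthrene is expected to outrun a seven-membered ring closure. The step is also achiral, the two aryl groups on C9 are enantiotopic, and nothing in A1 decides cis against trans. The chosen plan never places positive charge on C8 once C7 is attached and sets each stereocenter by a hydride or hydrogen delivery.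

Alternative 2: cut the A–C biaryl bond last. The forward key step would be a palladium-catalysed intramolecular C–H arylation of bromide A2, a dibenzocycloheptane with both stereocenters and a 2-bromo-3,5-dimethoxybenzyl group on C8. The arylpalladium on ring A can close a six-membered ring onto two C–H bonds: the one on ring C (meta to its only methoxy group) and the one on ring B ortho to C8 (ortho to a methoxy group, the more activated site). The structure does not secure the required regiochemistry. A2 would also have to be made by cation chemistry without a handle for absolute configuration, and the step count is not lower.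

Alternative 3: keep the nitrogen atom between C7 and C8 but make the C8–ring B bond on the nitrogen compound. The forward key step would be a chiral Brønsted acid-catalysed aza-Friedel–Crafts closure of the achiral cyclic aldimine A3, in which one of the two enantiotopic 3,4-dimethoxyphenyl groups on C9 attacks C8=N. This would set C8 and C9 together and give 17 directly, saving the hydrogenation. It is attractive, but both selectivities would rest on a seven-membered closure by a weakly nucleophilic dimethoxyarene, and cis against trans depends on whether the spectator aryl group sits pseudo-equatorial or pseudo-axial in the transition state, which the substrate does not fix. The chosen plan closes the seven-membered ring with a robust acylium and separates the two stereocenters into steps with a clear control element each.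

Key step: step 11

Remark 1: bis(3,4-dimethoxyphenyl)methanone (2) is treated as a purchasable compound.
Remark 2: the (R,R)-ligand in step 9 is assigned by analogy with transfer hydrogenation of 1-substituted 3,4-dihydroisoquinolines; if hydride goes to the other face, the (S,S)-ligand is used.

## Route

Step 1
Reactants: 1 methyl 2,4-dimethoxy-6-methylbenzoate; 2 bis(3,4-dimethoxyphenyl)methanone
Product: 4 3,3-bis(3,4-dimethoxyphenyl)-6,8-dimethoxy-3,4-dihydro-1H-isochromen-1-one, via hydroxy ester adduct 3 (not isolated)
Conditions: LiN(iPr)2 (1.2 equiv), THF, −78 °C; then 2, −78 → 0 °C; aq. NH4Cl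
Reagents that add atoms: none
Why: Lateral (benzylic) lithiation of the ortho-toluate, 1,2-addition to the non-enolisable diaryl ketone and lactonisation of the tertiary alkoxide onto the neighbouring ester (toluate-anion route to 3,4-dihydroisocoumarins). No stereocenter arises because the two aryl groups on C9 are identical.

Step 2
Reactants: 4 3,3-bis(3,4-dimethoxyphenyl)-6,8-dimethoxy-3,4-dihydro-1H-isochromen-1-one
Product: 6 11-(3,4-dimethoxyphenyl)-2,3,6,8-tetramethoxy-5H-dibenzo[a,d][7]annulen-5-one, via alkene acid 5 (not isolated)
Conditions: P2O5 in MeSO3H (1:10 w/w), 40 °C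
Reagents that add atoms: none
Why: Acid ionises the tertiary bis-benzylic C9–O bond, loss of a C10 proton gives the triarylethylene acid 5, and its acylium ion acylates the cis 3,4-dimethoxyphenyl ring para to a methoxy group (intramolecular Friedel–Crafts acylation closing the seven-membered ring). An acylium at C8 cannot eliminate, and one of the two identical aryl groups on C9 is always cis to the acid.

Step 3
Reactants: 6 11-(3,4-dimethoxyphenyl)-2,3,6,8-tetramethoxy-5H-dibenzo[a,d][7]annulen-5-one
Product: 7 11-(3,4-dimethoxyphenyl)-6-hydroxy-2,3,8-trimethoxy-5H-dibenzo[a,d][7]annulen-5-one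
Conditions: BCl3 (1.5 equiv), CH2Cl2, −78 → 0 °C; aq. NaHCO3
Reagents that add atoms: none
Why: Chelation-controlled mono-demethylation: boron binds the C8 carbonyl oxygen and the peri methoxy group on ring C, and chloride cleaves only that O–CH3 bond at low temperature.

Step 4
Reactants: 7 11-(3,4-dimethoxyphenyl)-6-hydroxy-2,3,8-trimethoxy-5H-dibenzo[a,d][7]annulen-5-one
Product: 8 11-(3,4-dimethoxyphenyl)-2,3,8-trimethoxy-5-oxo-5H-dibenzo[a,d][7]annulen-6-yl trifluoromethanesulfonate
Conditions: Tf2O (1.2 equiv), pyridine, CH2Cl2, 0 °C
Reagents that add atoms: trifluoromethanesulfonic anhydride, O=S(=O)(OS(=O)(=O)C(F)(F)F)C(F)(F)F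
Why: O-Sulfonylation of the phenol gives the aryl triflate that serves as the coupling handle on ring C, activated by the ortho carbonyl.

Step 5
Reactants: 9 2-bromo-3,5-dimethoxybenzaldehyde; 10 tert-butyl carbamate
Product: 11 tert-butyl N-[(2-bromo-3,5-dimethoxyphenyl)methyl]carbamate
Conditions: Et3SiH (3 equiv), CF3CO2H (2 equiv), MeCN, rt
Reagents that add atoms: none
Why: Reductive N-alkylation of a carbamate: the N-acyliminium ion from aldehyde and carbamate is reduced by hydride transfer from the silane (ionic hydrogenation), giving C7 with its nitrogen already attached.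

Step 6
Reactants: 11 tert-butyl N-[(2-bromo-3,5-dimethoxyphenyl)methyl]carbamate
Product: 12 tert-butyl N-{[3,5-dimethoxy-2-(4,4,5,5-tetramethyl-1,3,2-dioxaborolan-2-yl)phenyl]methyl}carbamate
Conditions: B2pin2 (1.5 equiv), Pd(OAc)2 (3 mol %), XPhos (6 mol %), KOAc (3 equiv), 1,4-dioxane, 100 °C
Reagents that add atoms: bis(pinacolato)diboron, CC1(C)OB(OC1(C)C)B1OC(C)(C)C(C)(C)O1
Why: Miyaura borylation of the aryl bromide; the bulky biaryl phosphine is chosen for the di-ortho-substituted, electron-rich bromide.

Step 7
Reactants: 8 11-(3,4-dimethoxyphenyl)-2,3,8-trimethoxy-5-oxo-5H-dibenzo[a,d][7]annulen-6-yl trifluoromethanesulfonate; 12 tert-butyl N-{[3,5-dimethoxy-2-(4,4,5,5-tetramethyl-1,3,2-dioxaborolan-2-yl)phenyl]methyl}carbamate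
Product: 13 tert-butyl N-({2-[11-(3,4-dimethoxyphenyl)-2,3,8-trimethoxy-5-oxo-5H-dibenzo[a,d][7]annulen-6-yl]-3,5-dimethoxyphenyl}methyl)carbamate
Conditions: Pd(OAc)2 (5 mol %), SPhos (10 mol %), K3PO4 (3 equiv), toluene/H2O (10:1), 90 °C
Reagents that add atoms: none
Why: Suzuki–Miyaura coupling forms the A–C biaryl bond; the triflate ortho to the ketone adds readily to zerovalent palladium and the dialkylbiaryl phosphine allows a tri-ortho-substituted biaryl. The biaryl axis needs no control because it is bridged in the next step.

Step 8
Reactants: 13 tert-butyl N-({2-[11-(3,4-dimethoxyphenyl)-2,3,8-trimethoxy-5-oxo-5H-dibenzo[a,d][7]annulen-6-yl]-3,5-dimethoxyphenyl}methyl)carbamate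
Product: 15 cyclic ketimine (C7H2–N=C8; C9=C10), via amino ketone 14 (not isolated)
Conditions: CF3CO2H/CH2Cl2 (1:4), rt; evaporate; then NaOAc, toluene, 4 Å molecular sieves, 90 °C
Reagents that add atoms: none
Why: Acidolysis of the tert-butyl carbamate frees the C7 amine, which condenses with the C8 ketone held next to it by the biaryl (imine formation closing the seven-membered 5H-dibenzo[c,e]azepine ring).

Step 9
Reactants: 15 cyclic ketimine (C7H2–N=C8; C9=C10)
Product: 16 (8S)-amine (C7H2–NH–C8H; C9=C10)
Conditions: RuCl(p-cymene)[(R,R)-TsDPEN] (2 mol %), HCO2H/Et3N (5:2), MeCN, 30 °C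
Reagents that add atoms: none
Why: Noyori–Ikariya asymmetric transfer hydrogenation of a cyclic aryl ketimine: Ru–H and the ligand N–H deliver hydride and proton to one face of the protonated C8=N through the outer-sphere six-membered transition state, so the catalyst sets C8. The triaryl-substituted C9=C10 alkene does not react with this hydride source.

Step 10
Reactants: 16 (8S)-amine (C7H2–NH–C8H; C9=C10)
Product: 17 (8S,9R)-amine (C7H2–NH–C8H; H8 and H9 cis)
Conditions: H2 (3 atm), PtO2 (5 mol %), EtOAc, rt
Reagents that add atoms: none
Why: Heterogeneous syn-hydrogenation of the triarylethylene; C9 is set by C8, because the azepine ring keeps the C8–N bond out of the pseudo-axial position, H8 is pseudo-axial and fixes the boat of the seven-membered carbocycle, and hydrogen adds to the exposed convex face of C9=C10, the face that carries H8. This puts H9 cis to H8 and ring D pseudo-equatorial; platinum is chosen over palladium to spare the doubly benzylic C8–N bond.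

Step 11
Reactants: 17 (8S,9R)-amine (C7H2–NH–C8H; H8 and H9 cis)
Product: 19 (8S,9R)-hepta-O-methyl ether of 20, via 1,1-diazene 18 (not isolated)
Conditions: N-(benzyloxy)-N-(pivaloyloxy)-4-(trifluoromethyl)benzamide (1.5 equiv), THF, 45 °C
Reagents that add atoms: none
Why: The secondary amine attacks the amide nitrogen of the reagent with loss of pivalate, and the resulting N-amino-N-benzyloxy amide rearranges (HERON-type 1,2-shift of the benzyloxy group to the acyl carbon) to benzyl 4-(trifluoromethyl)benzoate and the 1,1-diazene 18. 18 loses N2 by homolysis of the weaker, doubly benzylic C8–N bond and then of the C7–N bond, leaving a singlet biradical (diarylmethyl radical at C8, benzyl radical at C7) held about 2.5 Å apart by the A–C biaryl, and radical–radical combination forms the C7–C8 bond. The closest known reactions are the nitrogen deletion of bis-benzylic secondary amines with this reagent and the classical loss of N2 from the 1,1-diazene of 6,7-dihydro-5H-dibenzo[c,e]azepine to give 9,10-dihydrophenanthrene. The six-membered ring is closed by intramolecular combination of the two tethered benzylic radicals, a contraction of the azepine, and the seven-membered carbocycle is not touched. No new stereocenter forms, but C8 must keep its configuration: the C8 radical stays inside the boat-shaped dibenzocycloheptane, only its lobe on the ring A side can be reached by C7, and inversion of the boat would force H8 through the plane of ring C against ring A and put ring D on C9 pseudo-axial, so collapse over about 1 Å is expected to outrun inversion and give retention. C9 is remote from both radical centers, and any leakage at C8 would give a separable diastereomer, not the enantiomer. The step needs coupling to win over other radical exits: the two centers are tethered and cannot diffuse apart, and neither radical has a β-hydrogen, so disproportionation is not available.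

Step 12
Reactants: 19 (8S,9R)-hepta-O-methyl ether of 20
Product: 20 CNP0306974.2, the (8S,9R)-heptaphenol
Conditions: BBr3 (12 equiv), CH2Cl2, −78 °C → rt; MeOH, then H2O, under argon
Reagents that add atoms: none
Why: Lewis acid cleavage of aryl methyl ethers by BBr3 (bromide attacks the methyl group of the boron-bound ether), followed by hydrolysis of the aryl borates. The benzylic C–H and C–C bonds at C8 and C9 are not ionised under these conditions.

## Compound list

1 | methyl 2,4-dimethoxy-6-methylbenzoate | COC(=O)c1c(C)cc(OC)cc1OC | starting material
2 | bis(3,4-dimethoxyphenyl)methanone | COc1ccc(cc1OC)C(=O)c1ccc(OC)c(OC)c1 | starting material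
3 | methyl 2-[2,2-bis(3,4-dimethoxyphenyl)-2-hydroxyethyl]-4,6-dimethoxybenzoate (formed as its lithium alkoxide, not isolated) | COC(=O)c1c(OC)cc(OC)cc1CC(O)(c1ccc(OC)c(OC)c1)c1ccc(OC)c(OC)c1 | intermediate
4 | 3,3-bis(3,4-dimethoxyphenyl)-6,8-dimethoxy-3,4-dihydro-1H-isochromen-1-one | COc1cc(OC)c2c(c1)CC(OC2=O)(c1ccc(OC)c(OC)c1)c1ccc(OC)c(OC)c1 | intermediate
5 | 2-[2,2-bis(3,4-dimethoxyphenyl)ethenyl]-4,6-dimethoxybenzoic acid (not isolated) | COc1cc(OC)c(C(=O)O)c(c1)C=C(c1ccc(OC)c(OC)c1)c1ccc(OC)c(OC)c1 | intermediate
6 | 11-(3,4-dimethoxyphenyl)-2,3,6,8-tetramethoxy-5H-dibenzo[a,d][7]annulen-5-one | COc1cc(OC)c2c(c1)C=C(c1ccc(OC)c(OC)c1)c1cc(OC)c(OC)cc1C2=O | intermediate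
7 | 11-(3,4-dimethoxyphenyl)-6-hydroxy-2,3,8-trimethoxy-5H-dibenzo[a,d][7]annulen-5-one | COc1cc(O)c2c(c1)C=C(c1ccc(OC)c(OC)c1)c1cc(OC)c(OC)cc1C2=O | intermediate
8 | 11-(3,4-dimethoxyphenyl)-2,3,8-trimethoxy-5-oxo-5H-dibenzo[a,d][7]annulen-6-yl trifluoromethanesulfonate | COc1cc(OS(=O)(=O)C(F)(F)F)c2c(c1)C=C(c1ccc(OC)c(OC)c1)c1cc(OC)c(OC)cc1C2=O | intermediate
9 | 2-bromo-3,5-dimethoxybenzaldehyde | COc1cc(C=O)c(Br)c(OC)c1 | starting material
10 | tert-butyl carbamate | CC(C)(C)OC(N)=O | starting material
11 | tert-butyl N-[(2-bromo-3,5-dimethoxyphenyl)methyl]carbamate | COc1cc(CNC(=O)OC(C)(C)C)c(Br)c(OC)c1 | intermediate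
12 | tert-butyl N-{[3,5-dimethoxy-2-(4,4,5,5-tetramethyl-1,3,2-dioxaborolan-2-yl)phenyl]methyl}carbamate | COc1cc(CNC(=O)OC(C)(C)C)c(B2OC(C)(C)C(C)(C)O2)c(OC)c1 | intermediate
13 | tert-butyl N-({2-[11-(3,4-dimethoxyphenyl)-2,3,8-trimethoxy-5-oxo-5H-dibenzo[a,d][7]annulen-6-yl]-3,5-dimethoxyphenyl}methyl)carbamate | CC(C)(C)OC(=O)NCc1cc(OC)cc(OC)c1-c1cc(OC)cc2C=C(c3ccc(OC)c(OC)c3)c3cc(OC)c(OC)cc3C(=O)c12 | intermediate
14 | 6-[2-(aminomethyl)-4,6-dimethoxyphenyl]-11-(3,4-dimethoxyphenyl)-2,3,8-trimethoxy-5H-dibenzo[a,d][7]annulen-5-one (not isolated) | NCc1cc(OC)cc(OC)c1-c1cc(OC)cc2C=C(c3ccc(OC)c(OC)c3)c3cc(OC)c(OC)cc3C(=O)c12 | intermediate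
15 | hepta-O-methyl cyclic ketimine: rings A and C bridged by C7H2–N=C8 (5H-dibenzo[c,e]azepine), C8 also bonded to ring B, C9=C10 alkene bearing ring D | COc1cc(OC)c2c(c1)CN=C1c3cc(OC)c(OC)cc3C(c3ccc(OC)c(OC)c3)=Cc3cc(OC)cc-2c31 | intermediate
16 | (8S)-amine: C8=N of 15 reduced to C8H–NH (6,7-dihydro-5H-dibenzo[c,e]azepine), C9=C10 retained | COc1cc(OC)c2c(c1)CN[C@H]1c3cc(OC)c(OC)cc3C(c3ccc(OC)c(OC)c3)=Cc3cc(OC)cc-2c31 | intermediate
17 | (8S,9R)-amine: 9,10-dihydro derivative of 16 with H8 and H9 cis; 19 with NH inserted between C7 and C8 | COc1cc(OC)c2c(c1)CN[C@H]1c3cc(OC)c(OC)cc3[C@@H](c3ccc(OC)c(OC)c3)Cc3cc(OC)cc-2c31 | intermediate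
18 | (8S,9R)-1,1-diazene of 17, N(+)(=N(−)) between C7 and C8 (not isolated) | COc1cc(OC)c2c(c1)C[N+](=[N-])[C@H]1c3cc(OC)c(OC)cc3[C@@H](c3ccc(OC)c(OC)c3)Cc3cc(OC)cc-2c31 | intermediate
19 | (8S,9R)-hepta-O-methyl ether of the target (all seven OH as OMe) | COc1cc(OC)c2c(c1)C[C@H]1c3cc(OC)c(OC)cc3[C@@H](c3ccc(OC)c(OC)c3)Cc3cc(OC)cc-2c31 | intermediate
20 | CNP0306974.2, (8S,9R)-heptaphenol | Oc1cc(O)c2c(c1)C[C@H]1c3cc(O)c(O)cc3[C@@H](c3ccc(O)c(O)c3)Cc3cc(O)cc-2c31 | target

## Step count and least certain steps

Total steps: 12. Longest linear sequence: 10 steps (steps 1, 2, 3, 4, 7, 8, 9, 10, 11, 12); the ring A branch is steps 5 and 6.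

Step 11 (key step). The most likely failures are slow N–N bond formation at the α-branched, biaryl-bridged nitrogen, tautomerisation of the 1,1-diazene to a hydrazone before N2 is lost, and partial loss of configuration at C8 if the seven-membered carbocycle inverts at the radical stage before the ring closes. Fallback: generate the same 1,1-diazene stepwise by the classical route, which tolerates hindered amines and runs at lower temperature. Setting out from 17, nitrosation (tBuONO, CH2Cl2, rt) gives the N-nitrosamine F1, reduction with LiAlH4 (THF, 0 °C) gives the N-amino azepine F2, and oxidation of F2 with HgO (CH2Cl2, 0 °C) forms 18, which loses N2 and returns to the route at 19.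

Step 9. Enantioface discrimination may be insufficient because both substituents on the C8=N carbon are aryl groups, and the hindered, conjugated ketimine may be reduced slowly. Fallback: give up catalyst control at this point and resolve. Setting out from 15, NaBH4 (MeOH, 0 °C) gives the racemic amine F3, which is resolved by crystallisation of its salt F4 with di-O-p-toluoyltartaric acid (whichever enantiomer crystallises the (S)-amine); aqueous NaOH liberates the free base and the route is rejoined at 16.

Step 2. In the strong acid, protonation of the alkene at C10 places positive charge on C9 and deactivates both dimethoxyphenyl rings, so the acylation may stall while sulfonation or demethylation intervene. Fallback: take the alkene out of play during the acylation. Setting out from 4, ionic hydrogenation (Et3SiH, CF3CO2H, CH2Cl2, rt) gives the saturated acid F5, cyclisation with (CF3CO)2O (CH2Cl2, rt) gives the dibenzosuberone F6 (racemic at C9), and dehydrogenation with DDQ (1,4-dioxane, 100 °C) restores C9=C10 and returns to the route at 6.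

Step 10. Hydrogenolysis of the doubly benzylic C8–N bond, poisoning of the catalyst by the amine, or incomplete facial selectivity on the flexible azepine may occur. Fallback: invert the order of the last two skeletal steps so that no C–N bond is present during hydrogenation. Setting out from 16, the anomeric amide of step 11 forms the 1,1-diazene F7, which loses N2 to the all-carbon alkene F8; hydrogenation of F8 (H2, 10% Pd/C, EtOAc/AcOH) on the convex face, now with C7 locked pseudo-equatorial by the dihydrophenanthrene, returns to the route at 19. The price is a flatter, more delocalised C8 radical in the deletion step.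

Step 7. Protodeboronation of the electron-rich, di-ortho-substituted boronate 12 and hydrolysis of triflate 8 may compete with a slow transmetalation. Fallback: exchange the roles of the partners. Setting out from 8, Miyaura borylation (B2pin2, PdCl2(dppf), KOAc, 1,4-dioxane, 90 °C) gives the boronate F9, which is coupled with bromide 11 (Pd(OAc)2, SPhos, K3PO4, toluene/H2O, 90 °C) to return to the route at 13.

## Further compounds

F1 | step 11 | N-nitrosamine of 17 | COc1cc(OC)c2c(c1)CN(N=O)[C@H]1c3cc(OC)c(OC)cc3[C@@H](c3ccc(OC)c(OC)c3)Cc3cc(OC)cc-2c31
F2 | step 11 | N-amino derivative (1,1-disubstituted hydrazine) of 17 | COc1cc(OC)c2c(c1)CN(N)[C@H]1c3cc(OC)c(OC)cc3[C@@H](c3ccc(OC)c(OC)c3)Cc3cc(OC)cc-2c31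
F3 | step 9 | racemic 16 | COc1cc(OC)c2c(c1)CNC1c3cc(OC)c(OC)cc3C(c3ccc(OC)c(OC)c3)=Cc3cc(OC)cc-2c31
F4 | step 9 | salt of 16 with di-O-p-toluoyltartaric acid (one enantiomer; the SMILES omits the configuration of the acid) | COc1cc(OC)c2c(c1)CN[C@H]1c3cc(OC)c(OC)cc3C(c3ccc(OC)c(OC)c3)=Cc3cc(OC)cc-2c31.OC(=O)C(OC(=O)c1ccc(C)cc1)C(OC(=O)c1ccc(C)cc1)C(O)=O
F5 | step 2 | 2-[2,2-bis(3,4-dimethoxyphenyl)ethyl]-4,6-dimethoxybenzoic acid | COc1cc(OC)c(C(=O)O)c(c1)CC(c1ccc(OC)c(OC)c1)c1ccc(OC)c(OC)c1
F6 | step 2 | racemic 11-(3,4-dimethoxyphenyl)-2,3,6,8-tetramethoxy-10,11-dihydro-5H-dibenzo[a,d][7]annulen-5-one | COc1cc(OC)c2c(c1)CC(c1ccc(OC)c(OC)c1)c1cc(OC)c(OC)cc1C2=O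
F7 | step 10 | (8S)-1,1-diazene of 16 | COc1cc(OC)c2c(c1)C[N+](=[N-])[C@H]1c3cc(OC)c(OC)cc3C(c3ccc(OC)c(OC)c3)=Cc3cc(OC)cc-2c31
F8 | step 10 | (8S)-9,10-didehydro derivative of 19 (C9=C10) | COc1cc(OC)c2c(c1)C[C@H]1c3cc(OC)c(OC)cc3C(c3ccc(OC)c(OC)c3)=Cc3cc(OC)cc-2c31
F9 | step 7 | 11-(3,4-dimethoxyphenyl)-2,3,8-trimethoxy-6-(4,4,5,5-tetramethyl-1,3,2-dioxaborolan-2-yl)-5H-dibenzo[a,d][7]annulen-5-one | COc1cc(B2OC(C)(C)C(C)(C)O2)c2c(c1)C=C(c1ccc(OC)c(OC)c1)c1cc(OC)c(OC)cc1C2=O
A1 | alternative 1 | 8-[2,2-bis(3,4-dimethoxyphenyl)ethyl]-2,4,6-trimethoxy-9,10-dihydrophenanthren-9-ol | COc1cc(OC)c2c(c1)CC(O)c1c(CC(c3ccc(OC)c(OC)c3)c3ccc(OC)c(OC)c3)cc(OC)cc-21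
A2 | alternative 2 | seco-bromide: 19 without the A–C biaryl bond, Br on ring A ortho to C7, configured as in 19 | COc1cc(C[C@H]2c3cc(OC)c(OC)cc3[C@@H](c3ccc(OC)c(OC)c3)Cc3cc(OC)ccc32)c(Br)c(OC)c1
A3 | alternative 3 | cyclic aldimine of rings A and C (C7H2–N=C8H) carrying the CH2–CH[3,4-(MeO)2C6H3]2 chain on ring C | COc1cc(OC)c2c(c1)CN=Cc1c(CC(c3ccc(OC)c(OC)c3)c3ccc(OC)c(OC)c3)cc(OC)cc-21
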